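(Readings and results stem from a simulated flask for an exercise, and the scatter is random.)

Amounts came first at the meeting: the first chemist wrote each charge of coupling partner as a fraction of the substrate charge, 22.7% on Tuesday, 54.5% on Saturday and 132% on Monday, and pointed out that the two runs below parity, where the partner is the limiting reagent, end on a plateau of target.

common to all: substrate 0.44 M; free catalyst 2.2 mM

| run | coupling partner | remark | time |
|---|---|---|---|
| Tuesday's | 0.10 M | run made earlier |  |
| Saturday's | 0.24 M | run made earlier |  |
| Monday's | 0.58 M | run made earlier |  |
| north-east | 0.120 M |  | 2.0 min |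
| east | 0.528 M |  | 2.0 min |

| run | time / s | target / % | substrate / % |
|---|---|---|---|
| Tuesday's | 10.0 | 14.4 | 85.6 |
| Tuesday's | 12.0 | 16.2 | 83.6 |
| Tuesday's | 25.0 | 21.8 | 78.1 |
| Tuesday's | 40.0 | 22.4 | 76.6 |
| Tuesday's | 80.0 | 22.2 | 76.9 |
| Saturday's | 10.0 | 21.9 | 77.5 |
| Saturday's | 12.0 | 24.8 | 74.8 |
| Saturday's | 25.0 | 42.9 | 56.1 |
| Saturday's | 40.0 | 51.2 | 46.9 |
| Saturday's | 80.0 | 52.6 | 46.8 |
| Monday's | 10.0 | 25.6 | 73.3 |
| Monday's | 20.0 | 44.4 | 52.1 |
| Monday's | 40.0 | 69.9 | 23.7 |
| Monday's | 60.0 | 81.6 | 8.7 |
| Monday's | 80.0 | 84.5 | 3.1 |

(each reading ± 0.5 percentage points)

- which of the two ends with the higher amount of target, in percent of the substrate charged ("neither" if they lie within 2 percentage points) (north-east / east / neither)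
- target at the end, in percent of the substrate charged, north-east
- target at the end, in percent of the substrate charged, east



She divided plateau target by partner charged, pooled the last readings of Tuesday's and Saturday's runs, and obtained 0.968, the target per partner. North-east charges 27.3%, and its 120 s is longer than the 80.0 s by which Saturday's run stood on its plateau, so she put north-east at 26.4%.

The second chemist replied that in east, with 120%, the same rule gives 116%, more than the substrate charge allows. At that end substrate is limiting, and he took target as one minus what is lost. He read the loss from Monday's last reading: target and substrate sum to 87.6%, so 12.4% is gone, out of a partner excess of 31.8%. He assumed that each lost target costs one further partner and that the excess decays exponentially, which gives a decay constant, read from Monday's run, of 0.00617 s⁻¹. Applied to east's excess of 20.0% over 2.0 min, this estimates a loss of 10.5%, so the meeting put east at 89.5% target.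

The forecast also said east, with 26.5% for north-east and 86.5% for east, holding that “excess partner costs yield”, and its east figure is lower than the meeting's.

The flasks give east: north-east 26.9%, east 88.2%.

    catalyst intermediate B → catalyst intermediate C (k = 17.0 s⁻¹)
    substrate + free catalyst → catalyst intermediate A (k = 27.0 M⁻¹ s⁻¹)
    catalyst intermediate C → free catalyst + target (k = 95.0 s⁻¹)
    coupling partner + catalyst intermediate A ⇌ catalyst intermediate B (K = 20.0 M⁻¹, k = 110 M⁻¹ s⁻¹)
    coupling partner + target → over-reaction product (k = 0.0120 M⁻¹ s⁻¹)

In east at 0.358 min, target is made 10.7 times as fast as it is used up, each step taken net, and at 2.00 min east holds 88.2% target beside 11.4% over-reaction product. North-east's result over its partner charge is 0.985, against the target per partner of 0.968 read from the earlier runs. A neighbour of east charged with 0.21 M of partner, 0.477 equiv, should by the target per partner end at 46.2%; that neighbour's computed result is 46.4% target, with 52% of its substrate left.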